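## Analysis of the target

The target is a 4,1′-biindole: ring system A is a 3,5-dibromo-7-methoxy-1H-indole, and its C4 carries N1′ of ring system B, a 2,5-dibromoindole. The C4–N1′ bond is a hindered aryl–nitrogen axis, flanked by C5–Br and C3a (with C3–Br peri to it) on one side and by C2′–Br and C7a′ on the other. It is the only stereogenic element, so there are no stereocentres to relate. Sensitive groups are the N1–H 3-bromoindole (acid- and light-labile), the 2-bromoindole (acid-labile) and four C–Br bonds, which forbid organolithium chemistry and make late palladium chemistry ambiguous. Two bromines are out of reach of electrophilic substitution on a finished biindole: C2′–Br, because indoles brominate at C3′ first, and C5–Br, because C5 is meta to the C7 methoxy group. The feature the route exploits lies in the benzenoid ring of A: N1′ at C4 is para to the methoxy group at C7, N1 at C7a is ortho to it, C5–Br is ortho to C4 and para to C7a, and C3a is the only unsubstituted carbon ortho to C7a. These six carbons are therefore those of a 2-bromo-4-methoxy-5-nitroaniline (compound 2 below), with the amino nitrogen as N1′ and the nitro nitrogen as N1. The C7 methoxy group is exactly the ortho substituent that a Bartoli annulation at C7a/C3a needs. The difficulty is thus not ring construction as such, but making a crowded N-aryl axis and placing four bromines on two indoles of similar reactivity without any step that must choose between carbon–halogen bonds.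

## Retrosynthetic reasoning

**11 ⇒ 9 (C3–Br).** The C3–Br bond is cut first because the N–H 3-bromoindole is the most fragile group and C3 of ring A is the one position where electrophilic bromine goes unaided. The forward step must distinguish C3 from C3′ of ring B. Only ring A has an acidic N–H, so it alone can react as its anion 10.

**9 ⇒ 7 (key disconnection: C3a–C3 and N1–C2).** The whole pyrrole ring of A is removed: the two-carbon unit C2–C3 goes back to a vinyl organomagnesium reagent and N1 goes back to the nitro group of 7. It is cut here and not at the C4–N1′ axis because the axis then never has to be made by joining two indoles. Until this step ring A is a robust nitroarene with no N–H and no nucleophilic C3, which lets ring B be built and brominated first. The forward Bartoli reaction must form the C3a–C3 bond next to the bulky C4 substituent; the C7 methoxy group blocks the other ortho position and promotes the rearrangement.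

**7 ⇒ 6 (C2′–Br).** The C2′ bromine is traced to the carbonyl oxygen of lactam 6. This places bromine at C2′ by the position of the carbonyl group and not by selectivity, and needs no metalation beside aryl bromides. The forward step is a deoxygenative bromination that aromatises ring B.

**6 ⇒ 5 (N1′–C7a′).** The second aryl bond to N1′ is cut inside the five-membered ring. The forward step is an intramolecular copper-catalysed amidation. The crowded nitrogen is arylated in a ring closure, and the only aryl iodide is the one held next to the nitrogen, so the three C–Br bonds are not in competition.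

**5 ⇒ 2 + 3 (N1′–C2′ amide bond).** An ordinary amide disconnection gives aniline 2 and arylacetic acid 3, activated as acid chloride 4. Acid 3 brings C2′, C3′, the benzenoid ring of B and C5′–Br in one piece.

**2 ⇒ 1 (C5–Br).** The future C5 bromine is introduced by bromination ortho to the amino group of 1. This is why C5–Br, unreachable on an indole, costs one step here.

## Alternatives that were turned down

**Alternative 1: N-arylation of two finished indoles (textbook).** The disconnection is the C4–N1′ bond between complete indoles. The forward key step is an Ullmann–Goldberg or Buchwald–Hartwig N-arylation of 5-bromo-1H-indole A2 with 4-iodo-7-methoxy-1H-indole A1 to give 4-(5-bromo-1H-indol-1-yl)-7-methoxy-1H-indole A3, followed by bromination. It was turned down for these reasons: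
- The metal has to pick the C4–I bond of A1 beside the C5–Br bond of A2, so self-coupling of A2 competes.
- A3 still lacks three bromines. Electrophilic bromination of A3 would go to C3 and C3′ and then to C6 (ortho to the methoxy group). It would never reach C2′, which needs a C2′ metalation that halogen–metal exchange at C5′–Br forbids. It would never reach C5, which is meta to the methoxy group and shielded by the N-aryl group.
- Carrying the bromines in, with 2,5-dibromo-1H-indole A4 as the N–H partner, turns the coupling into a fourfold ortho-substituted N-arylation with five competing carbon–halogen bonds.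
- With the N1 protection that A1 needs, it is no shorter than the chosen route.

**Alternative 2: aryne amino-bromination.** The disconnection cuts C4–N1′ and C5–Br together. In the forward key step, fluoride releases the aryne with its triple bond between C4 and C5 from 7-methoxy-1-(4-methylbenzenesulfonyl)-5-(trimethylsilyl)-1H-indol-4-yl trifluoromethanesulfonate A5. The nitrogen of A4 adds, and the aryl anion is trapped by an electrophilic bromine source. It was turned down for these reasons:
- The groups beside the triple bond are the ring-fusion carbon C3a and C6–H. The fused five-membered ring compresses the angle at C4 and opens it at C5, so C5 is the more electrophilic end. Nitrogen would enter at C5 and bromine at C4, the reverse of the target.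
- The C7 methoxy group is too remote to override this. The usual remedy, an inductively withdrawing group at C6, has no counterpart in the target (C6–H) and could not be removed beside four bromines.
- The anion of A4 is ambident (C3′ attack), and the aryl anion would be protonated by the N–H of A4 before it meets bromine.
- A5 needs five or six steps with N-protection.

**Alternative 3: oxidative union of like polarity (C4–H with N1′–H).** The disconnection uses the para relationship between C4 and the methoxy group. In the forward key step, 1-(5-bromo-7-methoxy-2,3-dihydro-1H-indol-1-yl)ethan-1-one A6 is oxidised by one electron (anodic, photoredox or with a trivalent-iodine oxidant) to its radical cation, which is captured at C4 by the N–H of A4. It was turned down for these reasons: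
- A4 is an electron-rich indole and is oxidised more easily than the bromo- and acyl-deactivated A6, so A4 becomes the radical cation and couples through C3′.
- The azoles that serve as nitrogen nucleophiles in such aminations are electron-poor, which A4 is not.
- C4 of A6 lies between C5–Br and the C3 methylene group, a doubly ortho-substituted site that intermolecular capture reaches poorly.
- The product would still need deacetylation and dehydrogenation of the indoline, so nothing is gained in steps.

Key step: step 5

Remark (assumption): the SMILES defines no configuration at the C4–N1′ axis, so the target is taken as the racemate; 1 and 3 are taken as catalogue compounds.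

## Route

Step 1
Reactants: 1 4-methoxy-3-nitroaniline
Product: 2 2-bromo-4-methoxy-5-nitroaniline
Conditions: NBS (1.0 equiv), MeCN, 0 °C → rt, dark
Reagents that add atoms: N-bromosuccinimide, O=C1CCC(=O)N1Br
Why: Electrophilic aromatic bromination directed by the amino group, the strongest donor; of its two ortho positions the one between NH2 and NO2 is shielded, so bromine should enter at C6 (para to the nitro group), the future C5 of ring A.

Step 2
Reactants: 2 2-bromo-4-methoxy-5-nitroaniline; 3 2-(5-bromo-2-iodophenyl)acetic acid
Product: 5 N-(2-bromo-4-methoxy-5-nitrophenyl)-2-(5-bromo-2-iodophenyl)acetamide, via acid chloride 4 (not isolated)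
Conditions: 3, (COCl)2 (1.2 equiv), DMF (cat.), CH2Cl2, 0 °C → rt; evaporate; then 2, pyridine (2 equiv), CH2Cl2, 0 °C → rt
Reagents that add atoms: oxalyl chloride, O=C(Cl)C(=O)Cl (supplies the chlorine of 4; no atom of it remains in 5)
Why: Nucleophilic acyl substitution (Schotten–Baumann-type amide formation); the acid chloride 4 is used because the ortho-bromo nitroaniline 2 is a weak nucleophile, and pyridine takes up the HCl.

Step 3
Reactants: 5 N-(2-bromo-4-methoxy-5-nitrophenyl)-2-(5-bromo-2-iodophenyl)acetamide
Product: 6 5-bromo-1-(2-bromo-4-methoxy-5-nitrophenyl)-1,3-dihydro-2H-indol-2-one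
Conditions: CuI (10 mol%), N,N′-dimethylethylenediamine (20 mol%), K3PO4 (2 equiv), toluene, 90 °C, Ar
Reagents that add atoms: none
Why: Intramolecular Ullmann–Goldberg amidation (5-exo closure at nitrogen): the copper amidate of 5 inserts into the C–I bond, the most reactive carbon–halogen bond present and the only one within reach of the nitrogen, so the crowded N1′–C7a′ bond forms inside a five-membered ring while the three C–Br bonds stay.

Step 4
Reactants: 6 5-bromo-1-(2-bromo-4-methoxy-5-nitrophenyl)-1,3-dihydro-2H-indol-2-one
Product: 7 2,5-dibromo-1-(2-bromo-4-methoxy-5-nitrophenyl)-1H-indole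
Conditions: POBr3 (2.5 equiv), imidazole (1.2 equiv), ClCH2CH2Cl, 80 °C; then ice-water
Reagents that add atoms: phosphoryl tribromide, O=P(Br)(Br)Br
Why: Deoxygenative bromination of a lactam (Vilsmeier-type activation): O-phosphorylation and bromide addition give a 2-bromo-3H-indolium ion that loses a C3′ proton to the aromatic 2-bromoindole, the known conversion of oxindoles into 2-bromoindoles; nitro, methoxy and aryl bromide groups are inert and imidazole buffers the HBr.

Step 5
Reactants: 7 2,5-dibromo-1-(2-bromo-4-methoxy-5-nitrophenyl)-1H-indole
Product: 9 5-bromo-4-(2,5-dibromo-1H-indol-1-yl)-7-methoxy-1H-indole, via nitrosoarene 8 (not isolated)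
Conditions: CH2=CHMgBr (3.5 equiv), THF, −45 °C; then sat. aq NH4Cl
Reagents that add atoms: vinylmagnesium bromide, C=C[Mg]Br
Why: Bartoli indole synthesis: the first equivalent of the Grignard reagent attacks an oxygen of the nitro group of 7 and, after loss of the magnesium enolate of acetaldehyde, leaves nitrosoarene 8. A second equivalent adds to the nitroso oxygen, and the resulting N-aryl-O-vinylhydroxylamine salt undergoes a [3,3]-sigmatropic shift that forms the C3a–C3 bond. The aldehyde so released is attacked by the anilide nitrogen in a 5-exo-trig closure (N1–C2 bond), the third equivalent acts as base to restore the benzene ring, and loss of water on work-up gives the pyrrole ring of A. The closest known reaction type is the Bartoli reaction of ortho-substituted nitroarenes, 2-nitroanisoles included, to 7-substituted indoles. Regioselectivity is fixed by the substrate: the shift can only end at C3a because the other ortho carbon, C7, carries the methoxy group, and this ortho substituent is also what steers the Grignard reagent to oxygen and drives the rearrangement. Chemoselectivity rests on the reagent: a vinyl Grignard reagent at −45 °C does not exchange with aryl or 2-indolyl bromides, and the position para to the nitro group is blocked by C5–Br against conjugate addition. No stereocentre is formed; the C4–N1′ axis is already present and stays racemic.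

Step 6
Reactants: 9 5-bromo-4-(2,5-dibromo-1H-indol-1-yl)-7-methoxy-1H-indole
Product: 11 3,5-dibromo-4-(2,5-dibromo-1H-indol-1-yl)-7-methoxy-1H-indole, via potassium indolide 10 (not isolated)
Conditions: KOH (2.5 equiv), DMF, 0 °C; then Br2 (1.0 equiv) in DMF, 0 °C; pour into ice-water
Reagents that add atoms: bromine, BrBr; potassium hydroxide, [K+].[OH-] (supplies the potassium of 10 only)
Why: Electrophilic C3 bromination of an indolide, the bromine counterpart of the standard iodine/KOH/DMF 3-iodination: only ring A has an N–H, so KOH turns it alone into the far more nucleophilic anion 10, which takes up bromine at C3, while the neutral, N-arylated and 2-bromo-deactivated ring B keeps its C3′–H; one equivalent of bromine at 0 °C guards against a second bromination.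

## Compound list

1 | 4-methoxy-3-nitroaniline | COc1ccc(N)cc1[N+](=O)[O-] | starting material
2 | 2-bromo-4-methoxy-5-nitroaniline | COc1cc(Br)c(N)cc1[N+](=O)[O-] | intermediate
3 | 2-(5-bromo-2-iodophenyl)acetic acid | OC(=O)Cc1cc(Br)ccc1I | starting material
4 | (5-bromo-2-iodophenyl)acetyl chloride | ClC(=O)Cc1cc(Br)ccc1I | intermediate
5 | N-(2-bromo-4-methoxy-5-nitrophenyl)-2-(5-bromo-2-iodophenyl)acetamide | COc1cc(Br)c(NC(=O)Cc2cc(Br)ccc2I)cc1[N+](=O)[O-] | intermediate
6 | 5-bromo-1-(2-bromo-4-methoxy-5-nitrophenyl)-1,3-dihydro-2H-indol-2-one | COc1cc(Br)c(N2C(=O)Cc3cc(Br)ccc32)cc1[N+](=O)[O-] | intermediate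
7 | 2,5-dibromo-1-(2-bromo-4-methoxy-5-nitrophenyl)-1H-indole | COc1cc(Br)c(-n2c(Br)cc3cc(Br)ccc32)cc1[N+](=O)[O-] | intermediate
8 | 2,5-dibromo-1-(2-bromo-4-methoxy-5-nitrosophenyl)-1H-indole | COc1cc(Br)c(-n2c(Br)cc3cc(Br)ccc32)cc1N=O | intermediate
9 | 5-bromo-4-(2,5-dibromo-1H-indol-1-yl)-7-methoxy-1H-indole | COc1cc(Br)c(-n2c(Br)cc3cc(Br)ccc32)c2cc[nH]c12 | intermediate
10 | potassium 5-bromo-4-(2,5-dibromo-1H-indol-1-yl)-7-methoxyindol-1-ide | COc1cc(Br)c(-n2c(Br)cc3cc(Br)ccc32)c2cc[n-]c12.[K+] | intermediate
11 | 3,5-dibromo-4-(2,5-dibromo-1H-indol-1-yl)-7-methoxy-1H-indole (racemic at the C4–N1′ axis) | COc1cc(Br)c(-n2c(Br)cc3cc(Br)ccc32)c2c(Br)c[nH]c12 | target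

## Step count and least certain steps

Total step count: 6. Longest linear sequence: 6 steps (1 → 2 → 5 → 6 → 7 → 9 → 11); 3 enters at step 2.

**Step 5 (key step).** The [3,3] shift has to deliver carbon to C3a, which lies next to the perpendicular 2-bromoindolyl group at C4. If the shift is slowed, the hydroxylamine stage is diverted to reduction at nitrogen (aniline, azo and azoxy formation). Attack of the Grignard reagent at C7 with loss of methoxide, activated by the ortho nitro group, can also compete. The fallback sets out from 7 and comes back at 9, and builds the pyrrole ring from the amine instead of the nitro group. Reduction of 7 with Fe powder and NH4Cl in aqueous ethanol at 70 °C should give 4-bromo-5-(2,5-dibromo-1H-indol-1-yl)-2-methoxyaniline F1. Sugasawa ortho-acylation of F1 with chloroacetonitrile, BCl3 and AlCl3 in 1,2-dichloroethane at reflux, followed by acidic hydrolysis of the ketimine, should give 1-[2-amino-5-bromo-6-(2,5-dibromo-1H-indol-1-yl)-3-methoxyphenyl]-2-chloroethan-1-one F2. The acyl group goes to C3a because the boron-bound nitrogen delivers the nitrile to its only free ortho position. NaBH4 in aqueous dioxane at reflux then reduces the ketone, the amine displaces chloride, and loss of water gives 9.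

**Step 4.** Once activated, the lactam is an electrophile, while the enol of unreacted 6 and C3′ of 7 are nucleophiles. Self-condensation of the Vilsmeier type can therefore compete, as can acid-induced decomposition of the 2-bromoindole on long heating with HBr. The fallback sets out from 6 and comes back at 7, with C3′ blocked by a traceless formyl group. A Vilsmeier–Haack–Arnold reaction of 6 (POBr3, DMF, CHCl3, 0 → 60 °C) formylates C3′ as the ring aromatises and should give 2,5-dibromo-1-(2-bromo-4-methoxy-5-nitrophenyl)-1H-indole-3-carbaldehyde F3. Pinnick oxidation (NaClO2, NaH2PO4, 2-methyl-2-butene, t-BuOH/THF/H2O) should give 2,5-dibromo-1-(2-bromo-4-methoxy-5-nitrophenyl)-1H-indole-3-carboxylic acid F4. Protodecarboxylation of F4 (Ag2CO3 cat., AcOH, DMSO, 120 °C) returns 7.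

**Step 3.** The amide nitrogen is electron-poor and has an ortho bromine, so its coupling may be slow. Then intermolecular coupling at C–Br bonds, arylation at the acidic C3′ methylene group, or aerobic oxidation of that methylene group can take over. The fallback sets out from 2 and comes back at 7 without a lactam. Nucleophilic aromatic substitution of 2 on 5-bromo-2-fluorobenzaldehyde (Cs2CO3, DMSO, 100 °C), where the ortho formyl group activates the fluoride, should give 5-bromo-2-[(2-bromo-4-methoxy-5-nitrophenyl)amino]benzaldehyde F5. Ramirez olefination (CBr4, PPh3, CH2Cl2, 0 °C) should give 4-bromo-N-(2-bromo-4-methoxy-5-nitrophenyl)-2-(2,2-dibromoethenyl)aniline F6. Intramolecular C–N coupling of the gem-dibromoalkene (Pd[P(t-Bu)3]2, K3PO4, toluene, 100 °C) closes ring B with C2′–Br in place and gives 7. With this bulky phosphine, oxidative addition of zerovalent palladium to aryl bromides is reversible, so only the alkenyl bromide is consumed.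

## Further compounds

F1 | step 5 | 4-bromo-5-(2,5-dibromo-1H-indol-1-yl)-2-methoxyaniline | COc1cc(Br)c(-n2c(Br)cc3cc(Br)ccc32)cc1N
F2 | step 5 | 1-[2-amino-5-bromo-6-(2,5-dibromo-1H-indol-1-yl)-3-methoxyphenyl]-2-chloroethan-1-one | COc1cc(Br)c(-n2c(Br)cc3cc(Br)ccc32)c(C(=O)CCl)c1N
F3 | step 4 | 2,5-dibromo-1-(2-bromo-4-methoxy-5-nitrophenyl)-1H-indole-3-carbaldehyde | COc1cc(Br)c(-n2c(Br)c(C=O)c3cc(Br)ccc32)cc1[N+](=O)[O-]
F4 | step 4 | 2,5-dibromo-1-(2-bromo-4-methoxy-5-nitrophenyl)-1H-indole-3-carboxylic acid | COc1cc(Br)c(-n2c(Br)c(C(=O)O)c3cc(Br)ccc32)cc1[N+](=O)[O-]
F5 | step 3 | 5-bromo-2-[(2-bromo-4-methoxy-5-nitrophenyl)amino]benzaldehyde | O=Cc1cc(Br)ccc1Nc1cc([N+](=O)[O-])c(OC)cc1Br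
F6 | step 3 | 4-bromo-N-(2-bromo-4-methoxy-5-nitrophenyl)-2-(2,2-dibromoethenyl)aniline | BrC(Br)=Cc1cc(Br)ccc1Nc1cc([N+](=O)[O-])c(OC)cc1Br
A1 | alternative 1 | 4-iodo-7-methoxy-1H-indole | COc1ccc(I)c2cc[nH]c12
A2 | alternative 1 | 5-bromo-1H-indole | Brc1ccc2[nH]ccc2c1
A3 | alternative 1 | 4-(5-bromo-1H-indol-1-yl)-7-methoxy-1H-indole | COc1ccc(-n2ccc3cc(Br)ccc32)c2cc[nH]c12
A4 | alternative 1 | 2,5-dibromo-1H-indole | Brc1cc2cc(Br)ccc2[nH]1
A5 | alternative 2 | 7-methoxy-1-(4-methylbenzenesulfonyl)-5-(trimethylsilyl)-1H-indol-4-yl trifluoromethanesulfonate | COc1cc([Si](C)(C)C)c(OS(=O)(=O)C(F)(F)F)c2ccn(S(=O)(=O)c3ccc(C)cc3)c12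
A6 | alternative 3 | 1-(5-bromo-7-methoxy-2,3-dihydro-1H-indol-1-yl)ethan-1-one | CC(=O)N1CCc2cc(Br)cc(OC)c21
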